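Friday's flask still has 74.0% of its starting material left over at 33 min, yet its last interval adds 3.00 × 10⁻⁴ M of product.

| flask | starting material | coupling partner | free catalyst | time |
|---|---|---|---|---|
| Friday's | 0.100 M | 0.150 M | 2.00 × 10⁻⁴ M |  |
| Thursday's | 0.100 M | 0.300 M | 2.00 × 10⁻⁴ M |  |
| Wednesday's | 0.100 M | 0.520 M | 2.00 × 10⁻⁴ M | 33 min |

| Friday's run: time / min | Friday's run: [product] / M | Thursday's run: time / min | Thursday's run: [product] / M |
|---|---|---|---|
| 6.6 | 0.0177 | 6.6 | 0.0255 |
| 13 | 0.0231 | 13 | 0.0317 |
| 20 | 0.0249 | 20 | 0.0353 |
| 26 | 0.0257 | 26 | 0.0366 |
| 33 | 0.0260 | 33 | 0.0381 |

(readings scatter by 5 × 10⁻⁴ M)

- how the opening rate goes with [coupling partner] round the charge of the Friday's run: the exponent of the rate at two percent of starting material gone to product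
- product in the Wednesday's run at 33 min, as a share of the starting material charged

- Overall: starting material + coupling partner -> product, with free catalyst as catalyst.
- Constant volume, constant temperature.
- Bound and free are read together.
- "The second partner" is coupling partner.
- An order is taken over about fifteen percent of the charge, up and down.

Here are two ways of reading these runs, both my own. Starting material is charged in the smaller amount, and what remains of it is its charge minus c(product). If the rate is first order in it, the right measure of progress is the depth, the logarithm of charge over remainder. At the last reading the depth is 0.301 on Friday and 0.480 on Thursday. As a power of the partner charge, that gives an exponent of 0.672, and carried to Wednesday's charge, a share of 50.0%.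

The second way squares c(product) and divides by the partner charge. At the first reading this gives 0.00209 M on Friday and 0.00217 M on Thursday. At the last it gives 0.00451 M and 0.00484 M. The mean of the last pair, 0.00467 M, is the squared yield per partner. It puts Wednesday's share at 49.3%.

The two shares stand close, but both come from the same last readings, so their closeness is no check on either law. The exponents part. If the rate follows the partner and falls as one over product, the squared yield per partner comes out common at one clock, as these readings nearly show: exponent 1. The depth compares at one clock, where Thursday's flask holds more product than Friday's. The opening exponent is asked at equal product, so the clock comparison cheats, and I commit to 1.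

The forecast gives an exponent of 0.7 (0.5 to 0.95), on “an average order of about 0.65”, and a share of 48% (42% to 57%).

The flask gives an exponent of 1.0 and a share of 48.7%.

    2 free catalyst ⇌ catalyst dimer, settled at all times (1160 M⁻¹)
    free catalyst + starting material + coupling partner → product + free catalyst (5316 M⁻² min⁻¹)
    free catalyst + product ⇌ catalyst-product complex, settled at all times (290.0 M⁻¹)
    coupling partner → lost reagent (0.07920 min⁻¹)

Where two percent of Friday's starting material has turned, the rates are 0.0083 M min⁻¹ on Friday and 0.017 M min⁻¹ on Thursday. Wednesday's squared yield per partner is 0.00455 M, against the 0.00467 M carried over. Product binding free catalyst as catalyst-product complex is the main reason Wednesday's flask stands at 48.7%: the same run without that binding reaches 98.0%. At 0.0185 M, that run's squared yield per partner is larger than the carried 0.00467 M.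

The runs come from a simulation on assumed constants, and the scatter is random.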